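# Total synthesis proposal for elenic acid, (2R,3E)-22-(4-hydroxyphenyl)-2,4-dimethyldocos-3-enoic acid

Atom numbering of the target: C1 is the carboxyl carbon, C2 the stereocentre, C3=C4 the alkene, C5–C22 the methylene chain, and the arene sits on C22.

## Analysis of the target

- **Skeleton.** Elenic acid (15) is an open-chain C22 acid. C1 is the carboxyl carbon and C2 is a tertiary stereocentre bearing a methyl group. C3=C4 is an E-configured trisubstituted alkene with a methyl group on C4. C5–C22 is an unbranched run of eighteen CH2 groups, and C22 carries the only ring, a para-hydroxyphenyl group.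
- **Stereochemistry.** There is one stereocentre (2R) and one stereogenic double bond (3E). They are joined directly by the C2–C3 σ bond, so all stereochemical information sits in the four-atom head C1–C4.
- **Sensitivity of the head.** C2–H is both α to the C1 carboxyl group and allylic to C3=C4. Base racemises C2 or moves the alkene into conjugation (C2=C3). Strong protic acid protonates C3 and lets the carboxyl oxygen close on the tertiary C4 cation to give a γ-lactone.
- **Alkene geometry.** The two substituents on C4, CH3 and C5H2, are almost equal in size. Any carbonyl olefination that makes C3=C4 therefore has little to tell E from Z.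
- **Chain and phenol.** The C5–C22 chain offers no handle, makes every intermediate waxy, and forbids hydrogenation once C3=C4 is in place. The phenol is acidic and easily oxidised.
- **Feature exploited.** C2 is a carbon whose radical is planar and stabilised by the C1 carbonyl group, and it is bonded to the sp2 carbon C3. The unit H–C3=C4(CH3)–C5 is the exact imprint of a syn addition of methyl and metal to a terminal alkyne.
- **Consequence.** C2–C3 and C4–CH3 can be made in one operation in which a racemic C1–C2 building block is funnelled into the 2R configuration.

## Retrosynthetic reasoning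

**15 ⇒ 13 (unmasking only).** The O–tert-butyl bond at the C1 ester and the O–Si bond at the phenol are cut. Both groups leave without hydroxide and without free strong acid. The labile C2–H therefore never meets base while C1 is still an ester, and C3=C4 never meets a proton source able to start lactonisation. No skeletal bond is touched after the key step.

**13 ⇒ 9 + 10 (key disconnection; C2–C3 and C4–CH3 are cut together).**
- Cutting the sp3–sp2 bond C2–C3 separates the labile stereocentre from the alkene. It leaves C1, C2 and the C2-methyl group as the racemic commodity bromo ester 10.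
- Cutting C4–CH3 at the same time turns the alkene into the terminal triple bond of 9.
- The cut is placed here because C3=C4 formation cannot distinguish the two alkyl groups on C4. A cut at C1–C2 or C2–H would need a precursor that already contains the E-alkene.
- The gain is that 9 has no stereocentre and no stereogenic alkene, and 10 needs no enantiopurity.
- The forward reaction has to add methyl and metal syn and regioselectively to 9. It must pass the alkenyl group on with retention, and convert both enantiomers of 10 through one planar C2 radical into (2R)-13 under control of a chiral nickel catalyst. This is a stereoconvergent three-component union.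

**9 ⇒ 4 + 6 (C13–C14).** The featureless chain is cut in its middle by an sp3–sp3 disconnection. The position is dictated by supply: a C9 and a C11 catalogue building block add up to the required twenty chain carbons of 9. The forward coupling has to join a primary alkyl Grignard reagent to a primary bromide while the acidic alkyne C–H of 6 is masked in the flask.

**4 ⇒ 1 + 2 (C22–aryl) and 6 ⇒ 5 (C–Br from C–OH).** The arene is attached as its Grignard reagent to one end of the symmetrical dibromide 2. This gives 4 with the second bromide already in place for the next coupling. Bromide 6 comes from the commercial alkynol 5 by one functional group change.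

## Alternatives that were turned down

**Alternative 1:** (textbook) Disconnection of C3=C4 by carbonyl olefination, with C2 taken from the chiral pool.
- *Forward key step:* Wittig reaction of the α-branched, non-stabilised ylide A2 with the protected hydroxy aldehyde A1 to give alkene A3. Release of O1 and two oxidations then bring C1 to the acid.
- *Why turned down:*
  - In the oxaphosphetane the two groups on the ylide carbon (CH3 and C5H2) are nearly the same size. Nothing in the structure controls the geometry at C3=C4.
  - The strongly basic ylide meets an aldehyde with an enolisable C2–H, so the purchased stereocentre is at risk in the very step that uses it.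
  - A2 needs its own secondary halide carrying the whole aryl-C18 chain.
  - C1 arrives in the wrong oxidation state, so several protecting-group and redox operations follow the key step, one of them through an α-chiral β,γ-unsaturated aldehyde.

**Alternative 2:** Disconnection of C1–C2, in which the carboxyl carbon is added to a diene.
- *Forward key step:* rhodium-catalysed asymmetric, branched-selective hydroformylation of the terminal double bond of (E)-diene A4 to aldehyde A5, then oxidation to the acid.
- *Why turned down:*
  - A4 has to be made from the same alkyne 9 by methylalumination and vinylation. The E-alkene problem is therefore solved before the key step, not by it.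
  - The η3-allylrhodium intermediate spans C2–C4 and can lose the C3=C4 geometry by σ–π–σ isomerisation, or deliver the formyl group with allylic transposition.
  - A5 enolises far more easily than an ester and has to survive warm hydroformylation conditions.
  - Diene formation and oxidation add two steps to the chosen route.

**Alternative 3:** Disconnection of C2–H by enzymatic desymmetrisation.
- *Forward key step:* an arylmalonate decarboxylase (cofactor-free decarboxylase class) removes one carboxyl group of the prochiral diacid A6 and protonates the enediolate from one face. Enzymes of this class accept α-aryl- and small α-alkenyl-α-methylmalonic acids. The R sense of the wild type would fit 15.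
- *Why turned down:*
  - A6 is not simpler than the product. It needs the same C2–C3 bond, now to a fully substituted carbon, and the hydrolysis of two hindered esters.
  - The β,β-disubstituted alkenyl group is twisted out of the plane of the enediolate by allylic strain with the C4 substituents. This weakens the π-stabilisation the enzyme relies on.
  - A C22 amphiphile forms micelles in buffer, and its chain has to leave a pocket shaped for flat, small π-systems.

Key step: step 4

Remark on the chemistry (assumption): the sense of induction of the nickel/bis(oxazoline) catalyst for this pair of partners cannot be derived safely from analogy. Both enantiomers of the ligand are commercial, and the route assumes the one that gives (2R)-13.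

## Route

Step 1
Reactants: 1 (4-bromophenoxy)(tert-butyl)dimethylsilane; 2 1,9-dibromononane
Product: 4 [4-(9-bromononyl)phenoxy](tert-butyl)dimethylsilane, via arylmagnesium bromide 3 (not isolated)
Conditions: 1, Mg, THF, 40 °C; then added to 2 (4 equiv), Li2CuCl4 (3 mol %), THF, 0 °C → rt; excess 2 distilled off
Reagents that add atoms: none
Why: Copper-catalysed Grignard–alkyl halide cross-coupling (aryl cuprate, SN2-type attack at a primary C–Br). The excess of the symmetrical dibromide 2 should keep substitution at the second end statistically small, and the aryl silyl ether is inert to magnesium and to the cuprate.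

Step 2
Reactants: 5 undec-10-yn-1-ol
Product: 6 11-bromoundec-1-yne
Conditions: CBr4, PPh3, CH2Cl2, 0 °C → rt
Reagents that add atoms: carbon tetrabromide, BrC(Br)(Br)Br
Why: Appel reaction, in which bromide displaces the oxyphosphonium ion at a primary carbon under neutral conditions. The terminal alkyne is not touched.

Step 3
Reactants: 4 [4-(9-bromononyl)phenoxy](tert-butyl)dimethylsilane; 6 11-bromoundec-1-yne
Product: 9 tert-butyl[4-(icos-19-yn-1-yl)phenoxy]dimethylsilane, via alkylmagnesium bromide 7 (not isolated), via bromomagnesium acetylide 8 (not isolated)
Conditions: 4, Mg, THF, 40 °C (→ 7); 6, EtMgBr (1.05 equiv), THF, 0 → 40 °C (→ 8); combined, Li2CuCl4 (5 mol %), NMP (4 equiv), THF, 0 °C → rt; aqueous work-up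
Reagents that add atoms: none
Why: Copper-catalysed sp3–sp3 Grignard–alkyl bromide cross-coupling that forms C13–C14. The acidic alkyne C–H of 6 is masked in the flask as acetylide 8, and an alkynyl group on copper is a non-transferable ligand, so only the alkyl group of 7 should reach the primary bromide. Work-up returns the terminal alkyne.

Step 4
Reactants: 9 tert-butyl[4-(icos-19-yn-1-yl)phenoxy]dimethylsilane; 10 tert-butyl 2-bromopropanoate (racemic)
Product: 13 tert-butyl (2R,3E)-22-{4-[(tert-butyldimethylsilyl)oxy]phenyl}-2,4-dimethyldocos-3-enoate, via (E)-alkenyldimethylalane 11 (not isolated), via (E)-alkenylzinc bromide 12 (not isolated)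
Conditions: Me3Al (2 equiv), Cp2ZrCl2 (20 mol %), CH2Cl2, 0 °C → rt; volatiles removed in vacuo; ZnBr2 (1.1 equiv), THF, 0 °C; NiCl2·glyme (10 mol %), 2,2′-isopropylidenebis(4-phenyl-2-oxazoline) (13 mol %, enantiomer as in the remark), rac-10 (2 equiv), THF, −30 °C; aq. Rochelle salt
Reagents that add atoms: trimethylaluminium, C[Al](C)C
Why: Proposed new method: the one-flask chain of Zr-catalysed methylalumination, Al-to-Zn exchange and nickel-catalysed enantioconvergent Negishi alkenylation has not been shown with an α-bromo ester as the electrophile; the closest known reaction types are the carboalumination/Negishi coupling tandem and the nickel- or cobalt-catalysed stereoconvergent alkenylations of racemic α-bromo esters, nitriles and ketones with alkenyl-silicon, -magnesium, -zinc and -zirconium reagents. The zirconocene/methylaluminium reagent adds CH3 and Al syn across the triple bond of 9, CH3 to the substituted carbon (future C4) and Al to the terminal carbon (future C3), so that in 11 the new methyl group is cis to the metal, which is the 3E geometry; the control elements are the concerted syn carbometalation and the steric bias of a terminal alkyne. Zinc bromide takes over the alkenyl group with retention to give 12, a nucleophile too weakly basic to enolise 10 or 13. A ligand-bound nickel(I) species abstracts bromine from either enantiomer of 10 and gives the same planar C2 radical, stabilised by the C1 ester; this radical is captured by the chiral alkenylnickel(II) complex formed from 12, and reductive elimination from nickel(III) forms C2–C3 with retention at C3. The configuration at C2 is therefore set only by the chiral bis(oxazoline) ligand in the capture/reductive elimination sequence, both enantiomers of 10 are funnelled into (2R)-13, and the bulky tert-butyl ester sharpens the distinction between ester and methyl group on the radical. No ring is closed. The step needs alkenyl rather than methyl transfer to nickel, which the faster transmetalation of sp2 groups, the removal of excess methylaluminium in vacuo and an excess of the cheap partner 10 should secure. It also needs 13 to survive without epimerisation or alkene migration, which the non-basic zinc and aluminium species and the low temperature should secure, and the silyl ether, eighteen CH2 groups away, takes no part.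

Step 5
Reactants: 13 tert-butyl (2R,3E)-22-{4-[(tert-butyldimethylsilyl)oxy]phenyl}-2,4-dimethyldocos-3-enoate
Product: 15 elenic acid, (2R,3E)-22-(4-hydroxyphenyl)-2,4-dimethyldocos-3-enoic acid, via trimethylsilyl ester 14 (not isolated)
Conditions: TMSOTf (2.5 equiv), 2,6-lutidine (3.5 equiv), CH2Cl2, 0 °C → rt; concentrated; TBAF (4 equiv), THF, 0 °C; cold 0.5 M HCl to pH 3–4, extraction
Reagents that add atoms: none
Why: Silyl-triflate-mediated tert-butyl ester cleavage (O-silylation of the carbonyl group, loss of the tert-butyl cation as the alkene, proton taken by the hindered base), followed by fluoride desilylation of both silyl groups. No free strong acid is present that could protonate C3 and start lactonisation onto C4. Fluoride meets C2–H only when C1 is a silyl ester that collapses at once to the carboxylate, whose α-proton is not removed, so 2R and 3E should be kept.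

## Compound list

1 | (4-bromophenoxy)(tert-butyl)dimethylsilane | CC(C)(C)[Si](C)(C)Oc1ccc(Br)cc1 | starting material
2 | 1,9-dibromononane | BrCCCCCCCCCBr | starting material
3 | {4-[(tert-butyldimethylsilyl)oxy]phenyl}magnesium bromide | CC(C)(C)[Si](C)(C)Oc1ccc([Mg]Br)cc1 | intermediate
4 | [4-(9-bromononyl)phenoxy](tert-butyl)dimethylsilane | CC(C)(C)[Si](C)(C)Oc1ccc(CCCCCCCCCBr)cc1 | intermediate
5 | undec-10-yn-1-ol | C#CCCCCCCCCCO | starting material
6 | 11-bromoundec-1-yne | C#CCCCCCCCCCBr | intermediate
7 | (9-{4-[(tert-butyldimethylsilyl)oxy]phenyl}nonyl)magnesium bromide | CC(C)(C)[Si](C)(C)Oc1ccc(CCCCCCCCC[Mg]Br)cc1 | intermediate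
8 | (11-bromoundec-1-yn-1-yl)magnesium bromide | Br[Mg]C#CCCCCCCCCCBr | intermediate
9 | tert-butyl[4-(icos-19-yn-1-yl)phenoxy]dimethylsilane | C#CCCCCCCCCCCCCCCCCCCc1ccc(O[Si](C)(C)C(C)(C)C)cc1 | intermediate
10 | tert-butyl 2-bromopropanoate (racemic) | CC(Br)C(=O)OC(C)(C)C | starting material
11 | [(1E)-20-{4-[(tert-butyldimethylsilyl)oxy]phenyl}-2-methylicos-1-en-1-yl]dimethylalane | C/C(=C\[Al](C)C)CCCCCCCCCCCCCCCCCCc1ccc(O[Si](C)(C)C(C)(C)C)cc1 | intermediate
12 | bromo[(1E)-20-{4-[(tert-butyldimethylsilyl)oxy]phenyl}-2-methylicos-1-en-1-yl]zinc | C/C(=C\[Zn]Br)CCCCCCCCCCCCCCCCCCc1ccc(O[Si](C)(C)C(C)(C)C)cc1 | intermediate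
13 | tert-butyl (2R,3E)-22-{4-[(tert-butyldimethylsilyl)oxy]phenyl}-2,4-dimethyldocos-3-enoate | C/C(=C\[C@@H](C)C(=O)OC(C)(C)C)CCCCCCCCCCCCCCCCCCc1ccc(O[Si](C)(C)C(C)(C)C)cc1 | intermediate
14 | trimethylsilyl (2R,3E)-22-{4-[(tert-butyldimethylsilyl)oxy]phenyl}-2,4-dimethyldocos-3-enoate | C/C(=C\[C@@H](C)C(=O)O[Si](C)(C)C)CCCCCCCCCCCCCCCCCCc1ccc(O[Si](C)(C)C(C)(C)C)cc1 | intermediate
15 | elenic acid, (2R,3E)-22-(4-hydroxyphenyl)-2,4-dimethyldocos-3-enoic acid | C/C(=C\[C@@H](C)C(=O)O)CCCCCCCCCCCCCCCCCCc1ccc(O)cc1 | target

## Step count and risk

Total step count: 5. Longest linear sequence: 4 (steps 1, 3, 4, 5); step 2 is a one-step side branch.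

**Step 4 (key step, proposed new method).**
- *What may go wrong:*
  - Enantioselectivity may erode because Lewis acidic aluminium species bind the bis(oxazoline) ligand or the ester.
  - Methyl transfer to nickel may compete with alkenyl transfer.
  - The electrophile may be lost by hydrodehalogenation or dimerisation.
  - A nickel hydride may move the alkene into conjugation.
  - The minor regioisomer of the methylalumination is carried through, because nothing is purified between the stages.
- *Fallback (known chemistry, stages separated, other metal pair):* 9 is methylaluminated as above and alane 11 is quenched with iodine to give the isolable (E)-alkenyl iodide F1, which is freed from its regioisomer. Iodine–lithium exchange (t-BuLi, 2 equiv, Et2O, −78 °C) gives the alkenyllithium F2, and MgBr2·OEt2 gives the alkenylmagnesium bromide F3. F3 is coupled with rac-10 under cobalt/bis(oxazoline) catalysis in THF at −80 °C, an enantioconvergent Kumada alkenylation of α-bromo esters and a known reaction type. The route is rejoined at 13.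

**Step 5.**
- *What may go wrong:* incompletely buffered triflic acid may protonate C3, followed by lactonisation onto C4. The ester cleavage may be sluggish because of the branched α-carbon. The alkene may migrate during a long exposure.
- *Fallback (redox detour instead of ester cleavage):* 13 is reduced with DIBAL-H (CH2Cl2, −78 → 0 °C) to the primary alcohol F4. F4 is oxidised with Dess–Martin periodinane/NaHCO3 to the aldehyde F5, which is taken on crude in a Pinnick oxidation (NaClO2, NaH2PO4, 2-methylbut-2-ene) to the O-silylated acid F6. TBAF in THF at 0 °C then frees the phenol, and the route is rejoined at 15.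

**Step 3.**
- *What may go wrong:* the acetylide may sequester copper so that catalysis stalls. Incompletely metalated alkyne may protonate the Grignard reagent. The Grignard reagent may undergo Wurtz-type homocoupling during its formation.
- *Fallback (alkyne made last, after all Grignard chemistry):* starting from 4, Grignard reagent 7 is coupled under the same copper catalysis with purchased 10-bromodecan-1-ol F7, pre-deprotonated with EtMgBr, to give the C19 alcohol F8. Dess–Martin oxidation gives the aldehyde F9. One-carbon homologation by the Colvin rearrangement (lithiated trimethylsilyldiazomethane, THF, −78 °C → rt; non-protic, so the aryl silyl ether stays) rejoins the route at 9.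

**Step 1.**
- *What may go wrong:* substitution may occur at both ends of the dibromide despite the excess. The aryl Grignard reagent may homocouple oxidatively on copper. Removing the non-polar excess reagent may be tedious.
- *Fallback (differentiated chain ends instead of statistics):* starting from 1, Sonogashira coupling with purchased non-8-yn-1-ol F10 (PdCl2(PPh3)2, CuI, Et3N, 70 °C) gives the arylalkynol F11. Hydrogenation (H2, Pd/C, EtOAc) gives the saturated alcohol F12, and an Appel reaction (CBr4, PPh3) rejoins the route at 4.

## Further compounds

F1 | step 4 | tert-butyl{4-[(19E)-20-iodo-19-methylicos-19-en-1-yl]phenoxy}dimethylsilane | C/C(=C\I)CCCCCCCCCCCCCCCCCCc1ccc(O[Si](C)(C)C(C)(C)C)cc1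
F2 | step 4 | [(1E)-20-{4-[(tert-butyldimethylsilyl)oxy]phenyl}-2-methylicos-1-en-1-yl]lithium | C/C(=C\[Li])CCCCCCCCCCCCCCCCCCc1ccc(O[Si](C)(C)C(C)(C)C)cc1
F3 | step 4 | [(1E)-20-{4-[(tert-butyldimethylsilyl)oxy]phenyl}-2-methylicos-1-en-1-yl]magnesium bromide | C/C(=C\[Mg]Br)CCCCCCCCCCCCCCCCCCc1ccc(O[Si](C)(C)C(C)(C)C)cc1
F4 | step 5 | (2R,3E)-22-{4-[(tert-butyldimethylsilyl)oxy]phenyl}-2,4-dimethyldocos-3-en-1-ol | C/C(=C\[C@@H](C)CO)CCCCCCCCCCCCCCCCCCc1ccc(O[Si](C)(C)C(C)(C)C)cc1
F5 | step 5 | (2R,3E)-22-{4-[(tert-butyldimethylsilyl)oxy]phenyl}-2,4-dimethyldocos-3-enal | C/C(=C\[C@@H](C)C=O)CCCCCCCCCCCCCCCCCCc1ccc(O[Si](C)(C)C(C)(C)C)cc1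
F6 | step 5 | (2R,3E)-22-{4-[(tert-butyldimethylsilyl)oxy]phenyl}-2,4-dimethyldocos-3-enoic acid | C/C(=C\[C@@H](C)C(=O)O)CCCCCCCCCCCCCCCCCCc1ccc(O[Si](C)(C)C(C)(C)C)cc1
F7 | step 3 | 10-bromodecan-1-ol (purchased) | OCCCCCCCCCCBr
F8 | step 3 | 19-{4-[(tert-butyldimethylsilyl)oxy]phenyl}nonadecan-1-ol | OCCCCCCCCCCCCCCCCCCCc1ccc(O[Si](C)(C)C(C)(C)C)cc1
F9 | step 3 | 19-{4-[(tert-butyldimethylsilyl)oxy]phenyl}nonadecanal | O=CCCCCCCCCCCCCCCCCCCc1ccc(O[Si](C)(C)C(C)(C)C)cc1
F10 | step 1 | non-8-yn-1-ol (purchased) | C#CCCCCCCCO
F11 | step 1 | 9-{4-[(tert-butyldimethylsilyl)oxy]phenyl}non-8-yn-1-ol | OCCCCCCCC#Cc1ccc(O[Si](C)(C)C(C)(C)C)cc1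
F12 | step 1 | 9-{4-[(tert-butyldimethylsilyl)oxy]phenyl}nonan-1-ol | OCCCCCCCCCc1ccc(O[Si](C)(C)C(C)(C)C)cc1
A1 | alternative 1 | (S)-3-[(tert-butyldimethylsilyl)oxy]-2-methylpropanal | O=C[C@@H](C)CO[Si](C)(C)C(C)(C)C
A2 | alternative 1 | (20-{4-[(tert-butyldimethylsilyl)oxy]phenyl}icosan-2-ylidene)triphenylphosphorane | CC(=P(c1ccccc1)(c1ccccc1)c1ccccc1)CCCCCCCCCCCCCCCCCCc1ccc(O[Si](C)(C)C(C)(C)C)cc1
A3 | alternative 1 | bis(tert-butyldimethylsilyl) ether of (2R,3E)-22-(4-hydroxyphenyl)-2,4-dimethyldocos-3-en-1-ol | C/C(=C\[C@@H](C)CO[Si](C)(C)C(C)(C)C)CCCCCCCCCCCCCCCCCCc1ccc(O[Si](C)(C)C(C)(C)C)cc1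
A4 | alternative 2 | tert-butyl{4-[(19E)-19-methyldocosa-19,21-dien-1-yl]phenoxy}dimethylsilane | C/C(=C\C=C)CCCCCCCCCCCCCCCCCCc1ccc(O[Si](C)(C)C(C)(C)C)cc1
A5 | alternative 2 | (2R,3E)-22-{4-[(tert-butyldimethylsilyl)oxy]phenyl}-2,4-dimethyldocos-3-enal | C/C(=C\[C@@H](C)C=O)CCCCCCCCCCCCCCCCCCc1ccc(O[Si](C)(C)C(C)(C)C)cc1
A6 | alternative 3 | 2-[(1E)-20-(4-hydroxyphenyl)-2-methylicos-1-en-1-yl]-2-methylpropanedioic acid | C/C(=C\C(C)(C(=O)O)C(=O)O)CCCCCCCCCCCCCCCCCCc1ccc(O)cc1
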